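The pyran ring of the 2H-chromene is opened at C4–C4a and C8a–O1. The ring oxygen O1 is attached at C8a, para to the acetyl-bearing C6 of the benzo ring, so a C8a–F bond is primed for SNAr and a C4a–Br bond for cross-coupling. In one operation aryl bromide 3 is joined to the Z-alkenylboron carbon of (R)-oxaborole 10 and the freed C2 tertiary alkoxide expels fluoride. This is a formal [4+2] annulation that leaves the C2 stereocentre, set by Sharpless epoxidation, untouched. Oxaborole 10 comes from boron-tethered ring-closing metathesis, which enforces the Z geometry, and carries a migration-resistant TBDPS ether.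

Key step: step 6

Remark: 18 is obtained in the enantiomeric purity delivered by the Sharpless step (step 3); should enrichment be needed, recrystallisation of alcohol 13 or of 18 is foreseen.

Step 1
Reactants: 1 1-(4-fluoro-2-hydroxyphenyl)ethanone
Product: 2 1-(5-bromo-4-fluoro-2-hydroxyphenyl)ethanone
Conditions: NBS (1.05 equiv), MeCN, 0 °C → rt
Reagents that add atoms: N-bromosuccinimide, O=C1CCC(=O)N1Br
Why: Electrophilic aromatic bromination goes para to the hydroxyl group (C5, also ortho to F and meta to the acetyl group), because the other activated position, C3, is wedged between OH and F and the chelated ketone resists α-bromination under neutral conditions.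

Step 2
Reactants: 2 1-(5-bromo-4-fluoro-2-hydroxyphenyl)ethanone
Product: 3 1-[5-bromo-4-fluoro-2-(methoxymethoxy)phenyl]ethanone
Conditions: MOMCl (1.5 equiv), i-Pr2NEt (2.0 equiv), CH2Cl2, 0 °C → rt
Reagents that add atoms: chloromethyl methyl ether, COCCl
Why: O-Alkylation of the phenol (MOM protection) is routine and removes the acidic OH that would otherwise become a ring-deactivating phenoxide under the basic conditions of step 6.

Step 3
Reactants: 4 2-methylprop-2-en-1-ol
Product: 6 tert-butyl{[(2R)-2-methyloxiran-2-yl]methoxy}diphenylsilane, via (S)-2-methylglycidol 5 (not isolated)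
Conditions: Ti(Oi-Pr)4 (5 mol %), L-(+)-diisopropyl tartrate (6 mol %), cumene hydroperoxide, 3 Å MS, CH2Cl2, −20 °C; P(OMe)3; then TBDPSCl, imidazole, DMAP (cat.), −20 → 0 °C
Reagents that add atoms: cumene hydroperoxide, CC(C)(OO)c1ccccc1; tert-butyl(chloro)diphenylsilane, CC(C)(C)[Si](Cl)(c1ccccc1)c1ccccc1
Why: In the Katsuki–Sharpless asymmetric epoxidation the titanium catalyst built from L-(+)-tartrate gives the (S)-epoxy alcohol and so sets the future C2 stereocentre by catalyst control, and in situ silylation avoids isolating the small water-soluble epoxy alcohol (the descriptor becomes R only because silicon raises the CIP rank of the CH2O arm).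

Step 4
Reactants: 6 tert-butyl{[(2R)-2-methyloxiran-2-yl]methoxy}diphenylsilane
Product: 7 (2R)-1-[(tert-butyldiphenylsilyl)oxy]-2-methylbut-3-en-2-ol
Conditions: Me3S+ I− (4 equiv), n-BuLi (3.8 equiv), THF, −10 °C → rt
Reagents that add atoms: trimethylsulfonium iodide, C[S+](C)C.[I-]
Why: One-carbon homologation of a terminal epoxide to an allylic alcohol with dimethylsulfonium methylide (ylide opening at the unsubstituted CH2, then ylide-mediated β-elimination of Me2S) leaves the C–O bond at the stereocentre intact, so the configuration is retained.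

Step 5
Reactants: 7 (2R)-1-[(tert-butyldiphenylsilyl)oxy]-2-methylbut-3-en-2-ol
Product: 10 (5R)-5-{[(tert-butyldiphenylsilyl)oxy]methyl}-5-methyl-1,2-oxaborol-2(5H)-ol, via mixed vinylboronate ester 8 (not isolated), via B-butoxy oxaborole 9 (not isolated)
Conditions: CH2=CHB(On-Bu)2 (1.5 equiv), toluene, 60 °C, reduced pressure; second-generation Grubbs catalyst RuCl2(H2IMes)(PCy3)(=CHPh) (5 mol %), CH2Cl2, 40 °C; THF/H2O work-up
Reagents that add atoms: dibutyl vinylboronate, C=CB(OCCCC)OCCCC; water, O
Why: In this boron-tethered ring-closing metathesis, transesterification ties the vinylboron unit to the tertiary hydroxyl, closure to the five-membered ring can only give the cis alkene, and aqueous work-up exchanges butoxy for hydroxyl to leave the stable cyclic boronic half-acid, with the stereocentre a spectator.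

Step 6
Reactants: 3 1-[5-bromo-4-fluoro-2-(methoxymethoxy)phenyl]ethanone; 10 (5R)-5-{[(tert-butyldiphenylsilyl)oxy]methyl}-5-methyl-1,2-oxaborol-2(5H)-ol
Product: 12 1-[(2R)-2-{[(tert-butyldiphenylsilyl)oxy]methyl}-7-(methoxymethoxy)-2-methyl-2H-chromen-6-yl]ethanone, via Z-styrenyl tertiary alcohol 11 (not isolated)
Conditions: 3 (1.0 equiv), 10 (1.2 equiv), Pd(dppf)Cl2·CH2Cl2 (5 mol %), Cs2CO3 (3 equiv), degassed 1,4-dioxane/H2O (10:1), 85 °C, then 100 °C
Reagents that add atoms: none
Why: Proposed new method: zerovalent palladium inserts into the C–Br bond of 3 (the C–F bond is inert to it), the carbonate-opened oxaborole 10 transmetalates its alkenyl carbon with retention of the cis geometry, and reductive elimination forms C4–C4a, after which water releases the tertiary alkoxide of 11. Held beside C8a by the Z alkene, this alkoxide adds to the fluorine-bearing carbon, and the Meisenheimer complex, stabilised by the para acetyl group, expels fluoride to form C8a–O1. The closest known reaction types are the Suzuki–Miyaura coupling of cyclic alkenylboronic half-acids (2,5-dihydro-1,2-oxaborol-2-ols) with aryl halides to give Z-γ-hydroxystyrenes and the intramolecular SNAr etherification of fluoroarenes para to an acyl group; only their merger in one flask to a 2H-chromene is new. The pyran ring closes in a 6-exo-trig addition–elimination, so that four atoms (O1, C2, C3, C4) are annulated onto the C4a–C8a edge of the benzo ring. No stereocentre is formed and C2 is never a reacting centre, so the configuration set in step 3 is carried through unchanged. The step needs chemoselectivity (coupling at bromine before anything happens at fluorine, closure by the tertiary oxygen only), which is secured by the fixed positions of Br and F, by the ring of 10 that can only deliver the Z alkene, by the MOM cap that prevents a deactivating phenoxide, and by the TBDPS ether that should not migrate to the tertiary alkoxide.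

Step 7
Reactants: 12 1-[(2R)-2-{[(tert-butyldiphenylsilyl)oxy]methyl}-7-(methoxymethoxy)-2-methyl-2H-chromen-6-yl]ethanone
Product: 13 1-[(2R)-2-(hydroxymethyl)-7-(methoxymethoxy)-2-methyl-2H-chromen-6-yl]ethanone
Conditions: TBAF (1.5 equiv), AcOH (1.5 equiv), THF, rt → 40 °C
Reagents that add atoms: none
Why: Fluoride-driven cleavage of the silyl ether (Si–F bond formation) frees the primary alcohol, and acetic acid buffering keeps the aryl ketone, the MOM ether and the chromene untouched.

Step 8
Reactants: 14 (E)-ferulic acid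
Product: 16 (2E)-3-[3-methoxy-4-(methoxymethoxy)phenyl]prop-2-enoic acid, via bis-MOM ferulate 15 (not isolated)
Conditions: MOMCl (2.5 equiv), i-Pr2NEt (3 equiv), CH2Cl2, 0 °C → rt; then LiOH (2 equiv), THF/H2O, rt; 1 M HCl to pH 4, 0 °C
Reagents that add atoms: chloromethyl methyl ether, COCCl; lithium hydroxide, [Li+].[OH-]
Why: Alkylation of phenol and carboxylate with MOMCl followed by saponification cleaves only the very labile acyloxymethyl ester, leaving the aryl MOM ether and the E alkene intact.

Step 9
Reactants: 13 1-[(2R)-2-(hydroxymethyl)-7-(methoxymethoxy)-2-methyl-2H-chromen-6-yl]ethanone; 16 (2E)-3-[3-methoxy-4-(methoxymethoxy)phenyl]prop-2-enoic acid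
Product: 17 [(2R)-6-acetyl-7-(methoxymethoxy)-2-methyl-2H-chromen-2-yl]methyl (2E)-3-[3-methoxy-4-(methoxymethoxy)phenyl]prop-2-enoate
Conditions: DCC (1.2 equiv), DMAP (0.2 equiv), CH2Cl2, 0 °C → rt
Reagents that add atoms: none
Why: Steglich esterification (carbodiimide activation, DMAP acyl transfer) acylates the only free hydroxyl, a primary alcohol, since both phenols are masked.

Step 10
Reactants: 17 [(2R)-6-acetyl-7-(methoxymethoxy)-2-methyl-2H-chromen-2-yl]methyl (2E)-3-[3-methoxy-4-(methoxymethoxy)phenyl]prop-2-enoate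
Product: 18 [(2R)-6-acetyl-7-hydroxy-2-methyl-2H-chromen-2-yl]methyl (2E)-3-(4-hydroxy-3-methoxyphenyl)prop-2-enoate
Conditions: 3 M aq. HCl/THF (1:3), 45 °C
Reagents that add atoms: none
Why: Acid-catalysed acetal hydrolysis should remove both aryl MOM ethers in one operation (the one ortho to the acetyl group first) under conditions too mild to hydrolyse the cinnamate ester or protonate the acyl-deactivated chromene, and C2 is not involved.

Compound list
1 | 1-(4-fluoro-2-hydroxyphenyl)ethanone | CC(=O)c1ccc(F)cc1O | starting material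
2 | 1-(5-bromo-4-fluoro-2-hydroxyphenyl)ethanone | CC(=O)c1cc(Br)c(F)cc1O | intermediate
3 | 1-[5-bromo-4-fluoro-2-(methoxymethoxy)phenyl]ethanone | CC(=O)c1cc(Br)c(F)cc1OCOC | intermediate
4 | 2-methylprop-2-en-1-ol | CC(=C)CO | starting material
5 | [(2S)-2-methyloxiran-2-yl]methanol, (S)-2-methylglycidol | C[C@]1(CO)CO1 | intermediate
6 | tert-butyl{[(2R)-2-methyloxiran-2-yl]methoxy}diphenylsilane | C[C@]1(CO[Si](c2ccccc2)(c2ccccc2)C(C)(C)C)CO1 | intermediate
7 | (2R)-1-[(tert-butyldiphenylsilyl)oxy]-2-methylbut-3-en-2-ol | C[C@](O)(CO[Si](c1ccccc1)(c1ccccc1)C(C)(C)C)C=C | intermediate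
8 | butyl (2R)-1-[(tert-butyldiphenylsilyl)oxy]-2-methylbut-3-en-2-yl ethenylboronate | C[C@](OB(OCCCC)C=C)(CO[Si](c1ccccc1)(c1ccccc1)C(C)(C)C)C=C | intermediate
9 | (5R)-2-butoxy-5-{[(tert-butyldiphenylsilyl)oxy]methyl}-5-methyl-2,5-dihydro-1,2-oxaborole | CC(C)(C)[Si](c1ccccc1)(c1ccccc1)OC[C@@]1(C)C=CB(OCCCC)O1 | intermediate
10 | (5R)-5-{[(tert-butyldiphenylsilyl)oxy]methyl}-5-methyl-1,2-oxaborol-2(5H)-ol | CC(C)(C)[Si](c1ccccc1)(c1ccccc1)OC[C@@]1(C)C=CB(O)O1 | intermediate
11 | 1-{5-[(1Z,3R)-4-[(tert-butyldiphenylsilyl)oxy]-3-hydroxy-3-methylbut-1-en-1-yl]-4-fluoro-2-(methoxymethoxy)phenyl}ethanone | CC(=O)c1cc(/C=C\[C@@](C)(O)CO[Si](c2ccccc2)(c2ccccc2)C(C)(C)C)c(F)cc1OCOC | intermediate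
12 | 1-[(2R)-2-{[(tert-butyldiphenylsilyl)oxy]methyl}-7-(methoxymethoxy)-2-methyl-2H-chromen-6-yl]ethanone | CC(C)(C)[Si](c1ccccc1)(c1ccccc1)OC[C@@]2(C)C=Cc3cc(C(C)=O)c(OCOC)cc3O2 | intermediate
13 | 1-[(2R)-2-(hydroxymethyl)-7-(methoxymethoxy)-2-methyl-2H-chromen-6-yl]ethanone | OC[C@@]1(C)C=Cc2cc(C(C)=O)c(OCOC)cc2O1 | intermediate
14 | (2E)-3-(4-hydroxy-3-methoxyphenyl)prop-2-enoic acid, ferulic acid | COc1cc(/C=C/C(=O)O)ccc1O | starting material
15 | methoxymethyl (2E)-3-[3-methoxy-4-(methoxymethoxy)phenyl]prop-2-enoate | COCOC(=O)/C=C/c1ccc(OCOC)c(OC)c1 | intermediate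
16 | (2E)-3-[3-methoxy-4-(methoxymethoxy)phenyl]prop-2-enoic acid | COCOc1ccc(/C=C/C(=O)O)cc1OC | intermediate
17 | [(2R)-6-acetyl-7-(methoxymethoxy)-2-methyl-2H-chromen-2-yl]methyl (2E)-3-[3-methoxy-4-(methoxymethoxy)phenyl]prop-2-enoate | COCOc1ccc(/C=C/C(=O)OC[C@@]2(C)C=Cc3cc(C(C)=O)c(OCOC)cc3O2)cc1OC | intermediate
18 | [(2R)-6-acetyl-7-hydroxy-2-methyl-2H-chromen-2-yl]methyl (2E)-3-(4-hydroxy-3-methoxyphenyl)prop-2-enoate | COc1cc(/C=C/C(=O)OC[C@@]2(C)C=Cc3cc(C(C)=O)c(O)cc3O2)ccc1O | target

Total step count: 10.
Longest linear sequence: 7 steps (steps 3, 4, 5, 6, 7, 9 and 10, from 4 to 18).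

Steps most likely to fail

Step 6. The ring closure may lag behind the coupling because carbonate generates little tertiary alkoxide, and meanwhile hydroxide can slowly attack the C–F bond or the alkenylboron unit can protodeboronate. The fallback uses known chemistry and closes the ring by metathesis instead; it sets out from 3 and 7 and returns at 12. The potassium alkoxide of 7 (KN(SiMe3)2, THF/DMF, 0 °C) displaces the fluoride of 3 in an intermolecular SNAr para to the acetyl group to give the aryl tertiary-allyl ether F1. Suzuki–Miyaura vinylation of its bromide with potassium vinyltrifluoroborate (Pd(dppf)Cl2, Cs2CO3, THF/H2O, 70 °C) gives the ortho-vinyl aryl ether F2. Ring-closing metathesis with second-generation Grubbs catalyst (CH2Cl2, 40 °C) then forms C3=C4 and delivers 12 with C2 untouched.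

Step 5. Transesterification of the hindered tertiary hydroxyl onto boron may remain incomplete, so that the catalyst only dimerises the vinylboronate. The fallback controls the Z geometry by a Wittig reaction; it sets out from 7 and returns at 10. Ozonolysis of 7 (O3, CH2Cl2/MeOH, −78 °C; Me2S) gives the α-hydroxy aldehyde F3. Stork–Zhao olefination (Ph3P+CH2I I−, NaN(SiMe3)2, THF/DMPU, −78 °C, the tertiary hydroxyl carried as its alkoxide) gives the Z-vinyl iodide F4. Iodine–lithium exchange with retention of geometry (t-BuLi, Et2O, −78 °C), trapping with B(Oi-Pr)3 and aqueous work-up close the oxaborole 10.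

Step 10. The guaiacol MOM ether may cleave slowly, and prolonged acid exposure could hydrolyse the cinnamate ester or hydrate the chromene alkene. The fallback applies no acid once the ester is in place; it sets out from 13 and 14 and returns at 18. The labile ortho-acyl MOM ether of 13 is removed first (1 M aq. HCl/THF, rt) to give the chelated phenol alcohol F5. Ferulic acid 14 is acetylated (Ac2O, pyridine) to O-acetylferulic acid F6. Steglich esterification at 0 °C acylates the primary hydroxyl of F5 in preference to the hydrogen-bonded phenol and gives the acetate-protected ester F7. Brief methanolysis of the aryl acetate (K2CO3 cat., MeOH, 0 °C), which is cleaved far faster than the conjugated alkyl ester, gives 18.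

Further compounds
F1 | step 6 | 1-[5-bromo-4-{[(2R)-1-[(tert-butyldiphenylsilyl)oxy]-2-methylbut-3-en-2-yl]oxy}-2-(methoxymethoxy)phenyl]ethanone | CC(=O)c1cc(Br)c(O[C@](C)(C=C)CO[Si](c2ccccc2)(c2ccccc2)C(C)(C)C)cc1OCOC
F2 | step 6 | 1-[4-{[(2R)-1-[(tert-butyldiphenylsilyl)oxy]-2-methylbut-3-en-2-yl]oxy}-5-ethenyl-2-(methoxymethoxy)phenyl]ethanone | CC(=O)c1cc(C=C)c(O[C@](C)(C=C)CO[Si](c2ccccc2)(c2ccccc2)C(C)(C)C)cc1OCOC
F3 | step 5 | (2S)-3-[(tert-butyldiphenylsilyl)oxy]-2-hydroxy-2-methylpropanal | C[C@](O)(CO[Si](c1ccccc1)(c1ccccc1)C(C)(C)C)C=O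
F4 | step 5 | (2R,3Z)-1-[(tert-butyldiphenylsilyl)oxy]-4-iodo-2-methylbut-3-en-2-ol | C[C@](O)(CO[Si](c1ccccc1)(c1ccccc1)C(C)(C)C)/C=C\I
F5 | step 10 | 1-[(2R)-7-hydroxy-2-(hydroxymethyl)-2-methyl-2H-chromen-6-yl]ethanone | OC[C@@]1(C)C=Cc2cc(C(C)=O)c(O)cc2O1
F6 | step 10 | (2E)-3-(4-acetoxy-3-methoxyphenyl)prop-2-enoic acid | CC(=O)Oc1ccc(/C=C/C(=O)O)cc1OC
F7 | step 10 | [(2R)-6-acetyl-7-hydroxy-2-methyl-2H-chromen-2-yl]methyl (2E)-3-(4-acetoxy-3-methoxyphenyl)prop-2-enoate | CC(=O)Oc1ccc(/C=C/C(=O)OC[C@@]2(C)C=Cc3cc(C(C)=O)c(O)cc3O2)cc1OC
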